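(Readings and results were computed for substances that don't exist, noise included.)

The product of these flasks is a chain, and its average length is the ratio of two amounts: monomer in chains over chains begun.

| flask | free monomer | pre-initiator | remark | time |
|---|---|---|---|---|
| oak | 0.12 M (fed, over 15 h) | 1.2 mM | run made earlier |  |
| cedar | 0.19 M (fed, over 15 h) | 1.2 mM | run made earlier |  |
| birch | 0.25 M (fed, over 15 h) | 1.8 mM | run made earlier |  |
| alpha | 0.25 M (fed, over 15 h) | 1.2 mM |  | 30 h |
| delta | 0.25 M (fed, over 15 h) | 1.2 mM |  | 8.0 h |

| run | time / h | monomer in chains / % |
|---|---|---|
| oak | 2.50 | 0 |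
| oak | 5.00 | 2.3 |
| oak | 8.00 | 4.1 |
| oak | 10.0 | 9.7 |
| oak | 12.0 | 16.4 |
| oak | 15.0 | 33.3 |
| oak | 20.0 | 62.9 |
| cedar | 1.00 | 0.5 |
| cedar | 3.00 | 0 |
| cedar | 5.00 | 0.6 |
| cedar | 8.00 | 4.1 |
| cedar | 10.0 | 9.3 |
| cedar | 15.0 | 41.1 |
| cedar | 20.0 | 69.0 |
| birch | 1.33 | 0.9 |
| birch | 2.50 | 0.5 |
| birch | 5.00 | 2.3 |
| birch | 10.0 | 17.5 |
| birch | 20.0 | 82.8 |

(each reading ± 1 percentage point)

- the average divides the monomer in chains by the number of chains begun, living and dead together
- percentages count the whole charge, also what has not yet gone in
- the earlier runs do not show the number of chains; that part of a forecast is a guess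

1. which of the two ends with the longer chains by the average number of monomer units in a chain (chains begun, living or dead) ("neither" if they lie within 10%) (alpha / delta / neither)
2. average number of monomer units in a chain (chains begun, living or dead) at the end, alpha
3. average number of monomer units in a chain (chains begun, living or dead) at the end, delta

The runs show no chain count, so I assumed that one pre-initiator begins one chain. I then reckoned Q = 208, the charge ratio: free monomer charged per pre-initiator charged, which is the length if both charges are used whole. For any moment,

length = Q × (share of free monomer in chains) / (share of pre-initiator that has begun chains).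

Oak and cedar both read 4.1% at 8.00 h despite different charges, so I treated uptake as first order in free monomer, with a pseudo-first-order constant k′ that measures the growing chains. I used cedar, which has alpha's pre-initiator charge, for both flasks. After its feed, cedar's free monomer gave

k′(late) = 0.128 h⁻¹.

Its gain around 8.00 h, divided by the free monomer then present, gave

k′(early) = 0.0353 h⁻¹.

So I reckoned early chains at 0.275 of late ones. Counting the late chains as the whole pre-initiator charge, alpha kept 8.59% free, so

alpha: 190
delta: 31.0

I committed to alpha being longer than delta by a ratio of 6.13.

The forecast also named alpha, but with 320 and 40 against my values, and it said: “The chain count is a guess.”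

The flask gave alpha, with 218 against 36.1.

    free monomer + living end → monomer in chains + living end, rate k1*[living end]*[free monomer] (k = 2.40 M⁻¹ min⁻¹)
    free monomer + initiator → living end + monomer in chains (k = 0.0370 M⁻¹ min⁻¹)
    pre-initiator → initiator (k = 0.00200 min⁻¹)
    free monomer → decomposition product (k = 3.90 × 10⁻⁷ min⁻¹)

Delta stood shorter than alpha because it stopped early: its length was 36.1, and the same recipe run on to alpha's time gave 218. At 8.00 h delta held 5.79% of the free monomer in chains, while its living ends already counted 33.4% of the pre-initiator charge, and Q times that quotient is 36.1. Alpha, the same recipe at 30.0 h, had shares of 93.6% and 89.4%, which give 218. A neighbour of alpha, with 0.10 M of free monomer, has a charge ratio of 83.3, and with 89.2% in chains it ended at 94.1.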